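**Retrosynthetic overview**

- Numbering: C1 carries the CH2 group (C7), C2 and C3 carry Br, C4 the aryl sulfate, C5 the free OH and C6 H. The plan rests on the unbroken Br(C2)–Br(C3)–O(C4)–O(C5) run on the single benzene ring, two vicinal oxygens directly beside a vicinal dibromide.
- The polar groups come off in reverse order: O5–H from a TIPS ether kept to the end, then the C7–O–S bond, then the C7 alcohol back to the aldehyde, then the C4–O–S bond.
- The C1–C7 bond is cut to an aryl iodide (iodine–magnesium exchange, then DMF). The iodine is placed para to the free O4–H of an O5-monosilylated 3,4-dibromocatechol.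
- The catechol comes from the cis-dihydrodiol of 1,2-dibromobenzene. Toluene dioxygenase and O2 make its C4–O and C5–O bonds in one event, and a diol dehydrogenase then rearomatises it.
- No ring is formed at any stage. The benzene ring is bought with 1,2-dibromobenzene, dearomatised in step 1 and restored in step 2, and the target has no stereocentre.

Key step: step 1

Assumption: the sulfate half-esters are written in the protonated form of the target SMILES; in the flask they are triethylammonium salts until the acidic resin of the last step, and the acid form is best neutralised (KHCO3) for storage.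

**Step 1**
Reactants: 1 1,2-dibromobenzene
Product: 2 (1S,2S)-3,4-dibromocyclohexa-3,5-diene-1,2-diol (cis-diol)
Conditions: E. coli JM109(pDTG601) whole cells (toluene dioxygenase, IPTG-induced), air sparge, glucose feed, mineral salts medium, pH 7.0–7.2, 35 °C; cells spun off, extraction with base-washed EtOAc, product kept cold
Reagents that add atoms: dioxygen, O=O
Why: The Rieske non-haem iron oxygenase of the toluene dioxygenase system binds O2 at its mononuclear iron centre (divalent iron in the resting enzyme), receives two electrons from NADH through its reductase and ferredoxin partners, and passes both oxygen atoms to the same face of one C=C edge of 1, so that the C4–O and C5–O bonds form together and the ring is dearomatised to the cis-diol. The closest known reaction type is the whole-cell toluene dioxygenase cis-dihydroxylation of halobenzenes and dihalobenzenes by recombinant E. coli, a class to which 1 belongs. No ring is closed, since the six-membered carbocycle of 1 is kept. Both new stereocentres (1S,2S) are set by the chiral active site, which offers one face and one of the two mirror-related edges of 1 to the iron-bound oxygen, and they are cis because both oxygens come from one metal-bound O2; they are transient and vanish in step 2. The selectivity needed is for the edge next to bromine (C3–C4 of 1) over the remote C4–C5 edge, and the substrate secures it through its bromines, which sit in the hydrophobic pocket as the halogen of a monohalobenzene does and leave the ortho/meta edge above the iron, while the mirror symmetry of 1 means that either bromine-flanked edge ends as the same catechol. The medium and the extract are held at or above pH 7 and cold, because acid dehydrates 2 to dibromophenols.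

**Step 2**
Reactants: 2 (1S,2S)-3,4-dibromocyclohexa-3,5-diene-1,2-diol
Product: 3 3,4-dibromobenzene-1,2-diol (3,4-dibromocatechol)
Conditions: resting cells of E. coli JM109(pDTG602) (supplies the NAD+-dependent cis-dihydrodiol dehydrogenase TodD), phosphate buffer pH 7.2, air, 30 °C; after full conversion adjusted to pH 5, ascorbic acid, EtOAc extraction under N2
Reagents that add atoms: none
Why: Enzymatic NAD+-dependent alcohol dehydrogenation (cis-dihydrodiol dehydrogenase) removes the two carbinol hydrogens, the gain of aromaticity makes it irreversible, both stereocentres are erased on purpose, and the neutral aqueous medium avoids both acid-induced dehydration of 2 and the C–Br hydrogenolysis that a metal-catalysed dehydrogenation would risk.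

**Step 3**
Reactants: 3 3,4-dibromobenzene-1,2-diol
Product: 4 2,3-dibromo-6-[(triisopropylsilyl)oxy]phenol (O5 silylated, O4–H free)
Conditions: TIPSCl (1.05 equiv), imidazole (2.5 equiv), DMF, 0 °C to 25 °C
Reagents that add atoms: triisopropylsilyl chloride (TIPSCl), CC(C)[Si](Cl)(C(C)C)C(C)C
Why: Regioselective O-silylation, in which the bulky silyl chloride takes the open hydroxyl O5–H and not O4–H wedged between O5 and the bromine on C3, any O4-silyl isomer can drain to 4 by a 1,4-oxygen-to-oxygen silyl shift because 4 keeps the more acidic O4–H free, and a second silylation at the crowded O4 is very slow.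

**Step 4**
Reactants: 4 2,3-dibromo-6-[(triisopropylsilyl)oxy]phenol
Product: 5 2,3-dibromo-4-iodo-6-[(triisopropylsilyl)oxy]phenol
Conditions: NIS (1.05 equiv), TFA (0.2 equiv), MeCN, 0 °C to 25 °C, dark
Reagents that add atoms: N-iodosuccinimide (NIS), O=C1CCC(=O)N1I
Why: Electrophilic aromatic iodination, in which the free O4–H is the strongest donor and both positions ortho to it (C3 and C5) are occupied, so the electrophile goes para to C1, whereas C6 is activated only by the weaker silyloxy donor and is screened by its isopropyl groups.

**Step 5**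
Reactants: 5 2,3-dibromo-4-iodo-6-[(triisopropylsilyl)oxy]phenol; 6 N,N-dimethylformamide
Product: 10 2,3-dibromo-4-hydroxy-5-[(triisopropylsilyl)oxy]benzaldehyde, via chloromagnesium phenolate 7 (not isolated), via C1-magnesiated phenolate 8 (not isolated), via magnesium hemiaminal alkoxide 9 (not isolated)
Conditions: LiCl (1 equiv), MeMgCl (1.0 equiv), THF, −30 °C; iPrMgCl·LiCl (1.1 equiv), −30 to −20 °C; DMF (3 equiv), −20 to 0 °C; 1 M HCl, 0 °C
Reagents that add atoms: N,N-dimethylformamide (6), CN(C)C=O
Why: Iodine–magnesium exchange on a magnesium phenolate followed by Bouveault aldehyde synthesis, in which MeMgCl first masks O4–H as its LiCl-solubilised salt 7, iPrMgCl·LiCl then exchanges only the C1–iodine bond (far faster than C–Br and helped by the adjacent bromine), the ortho-bromo arylmagnesium 8 neither loses MgBrCl to an aryne at this temperature nor undergoes the halogen dance of an aryllithium, and DMF adds once to give 9, which collapses to the aldehyde on acidic quench.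

**Step 6**
Reactants: 10 2,3-dibromo-4-hydroxy-5-[(triisopropylsilyl)oxy]benzaldehyde
Product: 11 2,3-dibromo-4-formyl-6-[(triisopropylsilyl)oxy]phenyl hydrogen sulfate
Conditions: SO3·NEt3 (4 equiv), N,N-dimethylacetamide, 60 °C; chromatography with CH2Cl2/MeOH
Reagents that add atoms: sulfur trioxide–triethylamine complex, CC[N+](CC)(CC)S(=O)(=O)[O-]
Why: O-sulfation of a phenol with an amine–SO3 complex, in which SO3 is small enough to reach O4 between the bromine and the silyl ether, O4–H is the only hydroxyl present, the slow-migrating TIPS group keeps O5 masked, and sulfating at the aldehyde stage blocks O4 before any leaving group sits on C7, which shuts off para-quinone methide formation later.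

**Step 7**
Reactants: 11 2,3-dibromo-4-formyl-6-[(triisopropylsilyl)oxy]phenyl hydrogen sulfate
Product: 12 2,3-dibromo-4-(hydroxymethyl)-6-[(triisopropylsilyl)oxy]phenyl hydrogen sulfate
Conditions: NaBH4 (1 equiv), MeOH, 0 °C; neutral aqueous work-up
Reagents that add atoms: none
Why: Chemoselective 1,2-hydride reduction of the aldehyde with NaBH4, to which the aryl sulfate monoanion, the aryl bromides and the aryl silyl ether are inert at 0 °C.

**Step 8**
Reactants: 12 2,3-dibromo-4-(hydroxymethyl)-6-[(triisopropylsilyl)oxy]phenyl hydrogen sulfate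
Product: 13 {2,3-dibromo-4-(sulfooxy)-5-[(triisopropylsilyl)oxy]phenyl}methyl hydrogen sulfate
Conditions: SO3·NEt3 (3 equiv), DMF, 25 to 40 °C; C18 chromatography with H2O/MeCN
Reagents that add atoms: sulfur trioxide–triethylamine complex, CC[N+](CC)(CC)S(=O)(=O)[O-]
Why: O-sulfation of a primary alcohol with an amine–SO3 complex, in which O4 and O5 are blocked so that only the C7 hydroxyl can react, and the benzylic sulfate monoanion formed is a poor electrophile because the ring carries two bromines and a sulfate in place of a para donor.

**Step 9**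
Reactants: 13 {2,3-dibromo-4-(sulfooxy)-5-[(triisopropylsilyl)oxy]phenyl}methyl hydrogen sulfate
Product: 14 [2,3-dibromo-5-hydroxy-4-(sulfooxy)phenyl]methyl hydrogen sulfate (CNP0301961.0)
Conditions: KHF2 (2.5 equiv), MeOH, 25 °C; then strong-acid cation-exchange resin (H+ form), H2O, 0–5 °C, freeze-dried at once
Reagents that add atoms: none
Why: Fluoride-induced cleavage of an aryl silyl ether, in which bifluoride attacks silicon and expels the good dibromoaryloxide leaving group under nearly neutral conditions that leave both sulfate monoester anions alone, and O5 lies meta to C7 so the freed phenol cannot push out the benzylic sulfate.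

**Compound list**

1 | 1,2-dibromobenzene | Brc1ccccc1Br | starting material
2 | (1S,2S)-3,4-dibromocyclohexa-3,5-diene-1,2-diol (cis) | O[C@H]1C=CC(Br)=C(Br)[C@H]1O | intermediate
3 | 3,4-dibromobenzene-1,2-diol | Oc1ccc(Br)c(Br)c1O | intermediate
4 | 2,3-dibromo-6-[(triisopropylsilyl)oxy]phenol | Oc1c(Br)c(Br)ccc1O[Si](C(C)C)(C(C)C)C(C)C | intermediate
5 | 2,3-dibromo-4-iodo-6-[(triisopropylsilyl)oxy]phenol | Ic1cc(O[Si](C(C)C)(C(C)C)C(C)C)c(O)c(Br)c1Br | intermediate
6 | N,N-dimethylformamide | CN(C)C=O | starting material
7 | chloromagnesium 2,3-dibromo-4-iodo-6-[(triisopropylsilyl)oxy]phenolate | Ic1cc(O[Si](C(C)C)(C(C)C)C(C)C)c(O[Mg]Cl)c(Br)c1Br | intermediate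
8 | chloromagnesium 2,3-dibromo-4-(chloromagnesio)-6-[(triisopropylsilyl)oxy]phenolate | Cl[Mg]c1cc(O[Si](C(C)C)(C(C)C)C(C)C)c(O[Mg]Cl)c(Br)c1Br | intermediate
9 | bis(chloromagnesium) salt of 2,3-dibromo-4-[(dimethylamino)(hydroxy)methyl]-6-[(triisopropylsilyl)oxy]phenol (racemic at the hemiaminal carbon) | CN(C)C(O[Mg]Cl)c1cc(O[Si](C(C)C)(C(C)C)C(C)C)c(O[Mg]Cl)c(Br)c1Br | intermediate
10 | 2,3-dibromo-4-hydroxy-5-[(triisopropylsilyl)oxy]benzaldehyde | O=Cc1cc(O[Si](C(C)C)(C(C)C)C(C)C)c(O)c(Br)c1Br | intermediate
11 | 2,3-dibromo-4-formyl-6-[(triisopropylsilyl)oxy]phenyl hydrogen sulfate | O=Cc1cc(O[Si](C(C)C)(C(C)C)C(C)C)c(OS(=O)(=O)O)c(Br)c1Br | intermediate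
12 | 2,3-dibromo-4-(hydroxymethyl)-6-[(triisopropylsilyl)oxy]phenyl hydrogen sulfate | OCc1cc(O[Si](C(C)C)(C(C)C)C(C)C)c(OS(=O)(=O)O)c(Br)c1Br | intermediate
13 | {2,3-dibromo-4-(sulfooxy)-5-[(triisopropylsilyl)oxy]phenyl}methyl hydrogen sulfate | O=S(=O)(O)OCc1cc(O[Si](C(C)C)(C(C)C)C(C)C)c(OS(=O)(=O)O)c(Br)c1Br | intermediate
14 | [2,3-dibromo-5-hydroxy-4-(sulfooxy)phenyl]methyl hydrogen sulfate (CNP0301961.0) | O=S(=O)(O)OCc1cc(O)c(OS(=O)(=O)O)c(Br)c1Br | target

**Total step count:** 9
**Longest linear sequence:** 9 steps (1 to 14)

**Steps most likely to fail**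

**Step 1.**
- Risk: the culture may be poisoned by the lipophilic substrate and stop converting. Part of the oxidation may drift to the remote edge. The diol may dehydrate during extraction and concentration.
- Fallback: this sets out from 1 and comes back at 3 by purely chemical oxygenation.
- Compound 1 is deprotonated beside bromine with LDA in THF at −78 °C in the presence of B(OiPr)3 (in situ quench) and hydrolysed to (2,3-dibromophenyl)boronic acid F1.
- Oxidation with H2O2/NaOH gives 2,3-dibromophenol F2.
- Casnati–Skattebøl ortho-formylation (MgCl2, Et3N, paraformaldehyde, MeCN, reflux) at the only free ortho position gives 3,4-dibromo-2-hydroxybenzaldehyde F3.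
- Dakin oxidation (H2O2, aqueous NaOH) then delivers 3.

**Step 2.**
- Risk: the dehydrogenase may turn over the crowded dibromo diol slowly. The catechol may inhibit the cells or autoxidise in the aerated buffer.
- Fallback: this sets out from 2 and comes back at 4, so step 3 is skipped and O4 and O5 are told apart while they are still sp3 carbinols.
- TIPSOTf (1.0 equiv) and 2,6-lutidine in CH2Cl2 at −78 °C silylate the less hindered hydroxyl remote from bromine. The product is (1S,6S)-2,3-dibromo-6-[(triisopropylsilyl)oxy]cyclohexa-2,4-dien-1-ol F4.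
- Swern oxidation ((COCl)2, DMSO, then Et3N, CH2Cl2, −78 °C) of the remaining carbinol gives (6S)-2,3-dibromo-6-[(triisopropylsilyl)oxy]cyclohexa-2,4-dien-1-one F5.
- F5 enolises under the amine base to 4.

**Step 5.**
- Risk: the exchange may be sluggish on the electron-rich phenolate. Warming to force it may cause loss of MgBrCl from the ortho-bromo arylmagnesium, that is, aryne decomposition.
- Fallback: this sets out from 5 and comes back at 10, running the exchange on a neutral, covalently masked ring.
- MOMCl and iPr2NEt in CH2Cl2 give [3,4-dibromo-5-iodo-2-(methoxymethoxy)phenoxy]triisopropylsilane F6.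
- iPrMgCl·LiCl in THF at −40 °C gives {2,3-dibromo-4-(methoxymethoxy)-5-[(triisopropylsilyl)oxy]phenyl}magnesium chloride F7.
- DMF then gives 2,3-dibromo-4-(methoxymethoxy)-5-[(triisopropylsilyl)oxy]benzaldehyde F8.
- Dilute HCl in THF/iPrOH at 25 °C removes the acetal, while the aryl TIPS ether stays, to give 10.

**Further compounds**

F1 | step 1 | (2,3-dibromophenyl)boronic acid | OB(O)c1cccc(Br)c1Br
F2 | step 1 | 2,3-dibromophenol | Oc1cccc(Br)c1Br
F3 | step 1 | 3,4-dibromo-2-hydroxybenzaldehyde | O=Cc1ccc(Br)c(Br)c1O
F4 | step 2 | (1S,6S)-2,3-dibromo-6-[(triisopropylsilyl)oxy]cyclohexa-2,4-dien-1-ol | CC(C)[Si](C(C)C)(C(C)C)O[C@H]1C=CC(Br)=C(Br)[C@H]1O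
F5 | step 2 | (6S)-2,3-dibromo-6-[(triisopropylsilyl)oxy]cyclohexa-2,4-dien-1-one | CC(C)[Si](C(C)C)(C(C)C)O[C@H]1C=CC(Br)=C(Br)C1=O
F6 | step 5 | [3,4-dibromo-5-iodo-2-(methoxymethoxy)phenoxy]triisopropylsilane | Ic1cc(O[Si](C(C)C)(C(C)C)C(C)C)c(OCOC)c(Br)c1Br
F7 | step 5 | {2,3-dibromo-4-(methoxymethoxy)-5-[(triisopropylsilyl)oxy]phenyl}magnesium chloride | Cl[Mg]c1cc(O[Si](C(C)C)(C(C)C)C(C)C)c(OCOC)c(Br)c1Br
F8 | step 5 | 2,3-dibromo-4-(methoxymethoxy)-5-[(triisopropylsilyl)oxy]benzaldehyde | O=Cc1cc(O[Si](C(C)C)(C(C)C)C(C)C)c(OCOC)c(Br)c1Br
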